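## Compound numbers used throughout

1 syringaldehyde; 2 O-benzylsyringaldehyde; 3 (S)-4-benzyl-2-oxazolidinone; 4 bromoacetyl bromide; 5 N-bromoacetyl imide; 6 methyl 5-bromovanillate; 7 aryloxyacetyl imide; 8 boron enolate of 7; 9 boron aldolate; 10 syn aldol adduct; 11 1,3-diol; 12 stannylene acetal; 13 bromo alcohol with primary benzyl ether; 14 benzodioxane methyl ester; 15 2',4',6'-trifluoroacetophenone; 16 lithium enolate of 15; 17 trifluorophenyl 1,3-diketone; 18 5,7-difluoroflavone; 19 7-benzyloxy-5-fluoroflavone; 20 5,7-bis(benzyloxy)flavone; 21 palstatin.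

Locants: flavone numbering for rings A and C (O1, C2 to C4, C4a, C5 to C8, C8a), primed locants for ring B, and C7'', C8'', C9'' for the three-carbon unit of the dioxane.

## Analysis of the target

Palstatin (21) is a flavonolignan: a 5,7-dihydroxyflavone whose ring B is fused through the oxygens on C3' and C4' to a 1,4-dioxane. The oxygen on C3' (meta to the flavone link) is bound to the benzylic carbon C7'', which carries a 4-hydroxy-3,5-dimethoxyphenyl group. The oxygen on C4' (flanked by the C5' methoxy group) is bound to C8'', which carries the C9'' hydroxymethyl group. C7'' and C8'' are the only stereocentres; they are adjacent, both R, and their substituents are trans on the dioxane. They lie far from the flavone, so they have to be set by reagent control. The sensitive groups are three phenols and a primary alcohol, the benzylic aryl ether C7''–O (prone to ionisation under acid and to hydrogenolysis) and the pyranone, which adds hard nucleophiles at C2. The difficulties are to build the dioxane with the right regiochemistry and absolute configuration, and then to build rings A and C without a long series of phenol protections. The strategy rests on ring A: C5, C7 and C8a each carry an oxygen, each is ortho or para to C4a (which bears the C4 carbonyl), and they are meta to one another. A 2,4,6-trifluorophenyl ketone is therefore an equivalent of ring A in which every C–F bond is an activated site for nucleophilic aromatic substitution: one for O1 and two for the phenols.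

## Retrosynthetic reasoning

21 to 20. The four hydroxyl groups are unveiled last from four benzyl ethers in one hydrogenolysis. Benzyl is chosen because it survives every basic step of the route and because the oxygen nucleophile that fills C5 and C7 can bring it along.

20 to 18. The C5–O and C7–O bonds are cut to C–F bonds. Both carbons are activated by the C4 carbonyl (ortho and para), and the oxygens already on the ring are meta to the carbon attacked, so they do not oppose the anionic intermediate. Ring A therefore needs no protection or differentiation while the skeleton is assembled.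

18 to 17. The O1–C8a bond is cut, which opens ring C to a 1,3-diketone carrying a 2,4,6-trifluorophenyl group. This is the central disconnection. The forward reaction has to make the enolate oxygen displace an ortho fluoride, and the symmetry of the trifluorophenyl ring means only one flavone can result.

17 to 14 and 15. The bond between C2 and C3 of the future flavone is cut as a crossed Claisen condensation between the non-enolisable methyl ester 14 and the enolate 16 of ketone 15. An ester at C1' is preferred over a methyl ketone because it is inert to the enolisation used earlier for the aldol reaction.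

14 to 13. The aryl–oxygen bond at C3' is cut to an aryl bromide and a secondary alcohol. Forming the bond at the aryl carbon leaves C7'' and C8'' untouched, and the position of the bromine fixes which oxygen carries which carbon.

13 to 11 to 10. In diol 11 both hydroxyl groups are beta to the aryl ether oxygen, so either could close a six-membered ring onto the bromide. The primary one is therefore benzylated selectively (through 12) before the closure, which also installs the benzyl ether needed at C9''. Diol 11 comes from aldol adduct 10 by reductive removal of the auxiliary under conditions that spare the aryl ester.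

10 to 7 and 2. The C7''–C8'' bond is cut as a syn aldol reaction of the boron enolate 8 with aldehyde 2. This single step sets both stereocentres: the syn relation becomes the trans relation in the dioxane, and the (4S) auxiliary gives the 8''R,7''R series.

7 to 6 and 5; 5 to 3 and 4; 2 to 1. The aryloxyacetyl imide comes from alkylation of the single phenol of 6 with the bromoacetyl imide 5, itself from 3 and 4. Aldehyde 2 comes from 1 by benzylation.

## Alternatives that were turned down

Alternative 1: The O(C3')–C7'' bond is cut at the stage of a methyl benzoate, and C7'' is a plain methylene in the precursor A2. In the forward step, anodic oxidation of the free syringyl phenol of A2 (carbon anode, fluorinated alcohol, ammonium electrolyte) would give a para-quinone methide, which the C3' hydroxyl traps to give A1. In its favour, no halide, metal or C7'' hydroxyl is needed, and only C8'' has to be made enantiopure beforehand. Against it, A2 holds two oxidisable phenols, and the product A1 keeps the syringyl phenol beside a more activated benzylic C–H, so over-oxidation, solvent capture and dimerisation of the quinone methide compete. The C7'' configuration would rest on substrate control from C8'' alone, and this electrochemical etherification has no close precedent on such a substrate. The flavone would still have to be built from A1 after reprotection. On step and protecting-group economy for the dioxane this alternative is stronger. The chosen strategy offers in its place a reagent-controlled aldol for both stereocentres, and a key step of a well-documented reaction type.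

Alternative 2: The O(C4')–C8'' bond is cut, with the C9'' hydroxyl released from a terminal epoxide. In the forward step the C4' phenoxide of A4 opens the oxirane at its inner carbon in a 6-exo fashion with inversion, under mild carbonate conditions, to give aldehyde A3. In its favour, the step is stereospecific, metal-free and mild, and on stereospecificity at C8'' it is at least as good as the chosen route. Against it, A4 requires a benzylic aryl ether at C7'' to be made with defined configuration next to an epoxide, from a catechol whose two hydroxyls must be distinguished; that benzylic centre bears a very electron-rich aryl group, so ionisation threatens its configuration. The phenoxide is para to a formyl group and weakly nucleophilic, and attack at the unhindered terminal carbon (7-endo) competes. From A3 the flavone would be built by a chalcone-type sequence with a protected trihydroxyacetophenone partner, which brings back ring A protecting groups and an oxidation. The chosen strategy has only one phenol in its ring B building block, so the dioxane regiochemistry is fixed by the bromine, and ring A arrives unprotected as fluorine.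

Alternative 3: The aryl–oxygen bond at C3' is cut, as in the chosen route, but closed with a palladium catalyst carrying a bulky di-tert-butylbiarylphosphine and a carbonate base, taking bromo alcohol A6 to acetal A5. In its favour, this etherification is well documented for secondary alcohols, runs under milder conditions than copper and leaves both stereocentres untouched; as a ring-closing method it is at least as good as step 7 here and could replace it on 13. Against it as a strategy, the palladium alkoxide of a secondary benzylic alcohol can undergo beta-hydride elimination to a ketone and a debrominated arene. The acetal removes the para acceptor and makes the aryl bromide more electron-rich. From A5 the aldehyde must be unmasked and the flavone built classically with protected ring A phenols. That strategy spends its key step on a bond the chosen route treats as a supporting step. The chosen strategy differs in where rings A and C come from: three C–F bonds stand in for three C–O bonds, and no ring A protection is carried through the skeleton-building steps.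

Key step: step 9

## Route

Assumption on the chemistry: in step 10 the fluoride para to the C4 carbonyl (C7) is taken to be exchanged before the one ortho to it (C5). Intermediate 19 is drawn on that basis; the opposite order would converge on the same product 20.

Step 1
Reactants: 1 syringaldehyde
Product: 2 4-(benzyloxy)-3,5-dimethoxybenzaldehyde
Conditions: BnBr, K2CO3, DMF, rt
Reagents that add atoms: benzyl bromide, BrCc1ccccc1
Why: Williamson ether synthesis on the acidic syringyl phenol; the benzyl ether withstands all later basic steps and leaves in step 11.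

Step 2
Reactants: 3 (S)-4-benzyl-2-oxazolidinone; 4 bromoacetyl bromide
Product: 5 (4S)-4-benzyl-3-(bromoacetyl)-1,3-oxazolidin-2-one
Conditions: n-BuLi, THF, −78 °C; then 4, −78 °C
Reagents that add atoms: none
Why: N-acylation of the lithiated oxazolidinone; acyl substitution at the acid bromide is much faster at −78 °C than displacement of the alkyl bromide.

Step 3
Reactants: 6 methyl 3-bromo-4-hydroxy-5-methoxybenzoate; 5 (4S)-4-benzyl-3-(bromoacetyl)-1,3-oxazolidin-2-one
Product: 7 methyl 4-{2-[(4S)-4-benzyl-2-oxo-1,3-oxazolidin-3-yl]-2-oxoethoxy}-3-bromo-5-methoxybenzoate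
Conditions: K2CO3, MeCN, rt
Reagents that add atoms: none
Why: Williamson-type SN2 alkylation of the phenoxide of 6 by the alpha-bromo imide, a strongly activated primary halide; the hindered, weakly basic phenoxide should alkylate at CH2 and not open the imide.

Step 4
Reactants: 7 methyl 4-{2-[(4S)-4-benzyl-2-oxo-1,3-oxazolidin-3-yl]-2-oxoethoxy}-3-bromo-5-methoxybenzoate; 2 4-(benzyloxy)-3,5-dimethoxybenzaldehyde
Product: 10 methyl 4-{[(1R,2S)-1-[4-(benzyloxy)-3,5-dimethoxyphenyl]-3-[(4S)-4-benzyl-2-oxo-1,3-oxazolidin-3-yl]-1-hydroxy-3-oxopropan-2-yl]oxy}-3-bromo-5-methoxybenzoate (syn aldol adduct), via dibutylboron Z-enolate 8 (not isolated), via dibutylboron aldolate 9 (not isolated)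
Conditions: Bu2BOTf, Et3N, CH2Cl2, −78 → 0 °C; 2, −78 → 0 °C; then pH 7 buffer, MeOH, H2O2, 0 °C
Reagents that add atoms: none
Why: Evans syn aldol reaction through the Z boron enolate and a closed chair (Zimmerman–Traxler) transition state; the Z enolate fixes the syn relation of the aryloxy and hydroxyl groups, and the benzyl group of the (4S) auxiliary shields one enolate face, which sets C8'' and C7'' as (2S,3R) in the acyl chain. This arrangement becomes 8''R,7''R once the imide carbonyl is a CH2O group; the aryl methyl ester cannot enolise and the aryl bromide is inert.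

Step 5
Reactants: 10 syn aldol adduct
Product: 11 methyl 4-{[(1R,2R)-1-[4-(benzyloxy)-3,5-dimethoxyphenyl]-1,3-dihydroxypropan-2-yl]oxy}-3-bromo-5-methoxybenzoate
Conditions: NaBH4, THF/H2O, 0 °C → rt
Reagents that add atoms: none
Why: Reductive removal of the auxiliary by hydride attack on the activated exocyclic imide carbonyl; an aryl methyl ester and an aryl bromide are not reduced by NaBH4 under these conditions, and neither stereocentre is touched.

Step 6
Reactants: 11 methyl 4-{[(1R,2R)-1-[4-(benzyloxy)-3,5-dimethoxyphenyl]-1,3-dihydroxypropan-2-yl]oxy}-3-bromo-5-methoxybenzoate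
Product: 13 methyl 4-{[(1R,2R)-3-(benzyloxy)-1-[4-(benzyloxy)-3,5-dimethoxyphenyl]-1-hydroxypropan-2-yl]oxy}-3-bromo-5-methoxybenzoate, via dibutylstannylene acetal 12 (not isolated)
Conditions: Bu2SnO, toluene, reflux (−H2O); then BnBr, Bu4NI, 80 °C
Reagents that add atoms: benzyl bromide, BrCc1ccccc1
Why: Regioselective O-alkylation through the six-membered stannylene acetal, which activates the less hindered primary oxygen, so the benzylic hydroxyl stays free. This caps the hydroxyl that could otherwise also close a six-membered ring in step 7.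

Step 7
Reactants: 13 methyl 4-{[(1R,2R)-3-(benzyloxy)-1-[4-(benzyloxy)-3,5-dimethoxyphenyl]-1-hydroxypropan-2-yl]oxy}-3-bromo-5-methoxybenzoate
Product: 14 methyl (2R,3R)-2-[(benzyloxy)methyl]-3-[4-(benzyloxy)-3,5-dimethoxyphenyl]-8-methoxy-2,3-dihydro-1,4-benzodioxine-6-carboxylate
Conditions: CuI (cat.), 3,4,7,8-tetramethyl-1,10-phenanthroline (cat.), Cs2CO3, toluene, 110 °C, Ar
Reagents that add atoms: none
Why: Intramolecular Ullmann-type aryl etherification of the secondary alkoxide with the ortho bromide; the new bond is made at the aryl carbon, so C7'' and C8'' keep their configuration and the syn aldol relation appears as the trans (2R,3R) dioxane. The position of the bromine fixes the regiochemistry of the ring.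

Step 8
Reactants: 14 benzodioxane methyl ester; 15 2',4',6'-trifluoroacetophenone
Product: 17 1-{(2R,3R)-2-[(benzyloxy)methyl]-3-[4-(benzyloxy)-3,5-dimethoxyphenyl]-8-methoxy-2,3-dihydro-1,4-benzodioxin-6-yl}-3-(2,4,6-trifluorophenyl)propane-1,3-dione, via lithium enolate 16 (not isolated)
Conditions: 15 (excess), LiN(SiMe3)2, THF, −78 °C; then 14, −78 °C → rt; aq. HCl
Reagents that add atoms: none
Why: Crossed Claisen condensation: the lithium enolate adds to the non-enolisable methyl ester, methoxide leaves, and deprotonation of the 1,3-diketone by the excess enolate drives the equilibrium. The hindered amide base and low temperature keep the C–F bonds intact.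

Step 9
Reactants: 17 trifluorophenyl 1,3-diketone
Product: 18 2-{(2R,3R)-2-[(benzyloxy)methyl]-3-[4-(benzyloxy)-3,5-dimethoxyphenyl]-8-methoxy-2,3-dihydro-1,4-benzodioxin-6-yl}-5,7-difluoro-4H-chromen-4-one
Conditions: K2CO3 (dry), DMF, 60 °C
Reagents that add atoms: none
Why: Carbonate deprotonates the 1,3-diketone, the most acidic site of 17, and the diketonate oxygen on the carbon bound to ring B adds to an ortho C–F carbon of the trifluorophenyl ring; the anionic sigma complex, with its charge delocalised onto the C4 carbonyl, expels fluoride and rearomatises (addition–elimination SNAr). The closest known reaction type is the base-mediated cyclisation of 1-(2-fluoroaryl)-1,3-diketones to chromones, with its nitrogen counterpart in quinolone synthesis. Ring C closes as a six-membered ring in which the attacked ortho carbon and its ipso neighbour both become ring atoms, that is a 6-endo-trig addition to the C(ortho)=C(ipso)–C4=O unit followed by loss of fluoride; O1–C8a is the only skeletal bond formed. No stereocentre is created, and C7'' and C8'' are far from any acidic or electrophilic site, so carbonate does not endanger them. Oxygen attack is required and is enforced by ring size, since attack through the central carbon or through the other enolate oxygen would give a four-membered ring. Only the ortho positions are within reach, and they are equivalent by the symmetry of the 2,4,6-trifluorophenyl group, so a single flavone can form. The two remaining fluorides of 18 are activated towards external nucleophiles, so the reaction is run with dry carbonate at moderate temperature and stopped at full conversion.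

Step 10
Reactants: 18 5,7-difluoroflavone
Product: 20 5,7-bis(benzyloxy)-2-{(2R,3R)-2-[(benzyloxy)methyl]-3-[4-(benzyloxy)-3,5-dimethoxyphenyl]-8-methoxy-2,3-dihydro-1,4-benzodioxin-6-yl}-4H-chromen-4-one, via 7-benzyloxy-5-fluoroflavone 19 (not isolated)
Conditions: BnOH, NaH, DMF, 0 °C; then 18, 0 → 60 °C
Reagents that add atoms: benzyl alcohol (as sodium benzyloxide), OCc1ccccc1
Why: Two successive nucleophilic aromatic substitutions (addition–elimination) of the fluorides para and ortho to the C4 carbonyl by benzyloxide; O1 and the first benzyloxy group are meta to the carbon attacked next, so they do not place charge against the anionic intermediate. Addition of the alkoxide at C2 of the pyranone is reversible, whereas loss of fluoride is not.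

Step 11
Reactants: 20 5,7-bis(benzyloxy)flavone
Product: 21 palstatin, 5,7-dihydroxy-2-[(2R,3R)-3-(4-hydroxy-3,5-dimethoxyphenyl)-2-(hydroxymethyl)-8-methoxy-2,3-dihydro-1,4-benzodioxin-6-yl]-4H-chromen-4-one
Conditions: H2 (1 atm), 10% Pd/C, THF/MeOH, rt
Reagents that add atoms: none
Why: Hydrogenolysis of the three aryl benzyl ethers and the primary alkyl benzyl ether over Pd/C; the cyclic benzylic C7''–O bond and the C2=C3 bond of the flavone react more slowly, so the reaction is stopped once the four benzyl groups are gone.

## Compound list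

1 | syringaldehyde (4-hydroxy-3,5-dimethoxybenzaldehyde) | COc1cc(C=O)cc(OC)c1O | starting material
2 | 4-(benzyloxy)-3,5-dimethoxybenzaldehyde | COc1cc(C=O)cc(OC)c1OCc1ccccc1 | intermediate
3 | (S)-4-benzyl-2-oxazolidinone | O=C1N[C@@H](Cc2ccccc2)CO1 | starting material
4 | bromoacetyl bromide | BrCC(Br)=O | starting material
5 | (4S)-4-benzyl-3-(bromoacetyl)-1,3-oxazolidin-2-one | O=C(CBr)N1C(=O)OC[C@@H]1Cc1ccccc1 | intermediate
6 | methyl 3-bromo-4-hydroxy-5-methoxybenzoate (methyl 5-bromovanillate) | COC(=O)c1cc(Br)c(O)c(OC)c1 | starting material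
7 | methyl 4-{2-[(4S)-4-benzyl-2-oxo-1,3-oxazolidin-3-yl]-2-oxoethoxy}-3-bromo-5-methoxybenzoate | COC(=O)c1cc(Br)c(OCC(=O)N2C(=O)OC[C@@H]2Cc2ccccc2)c(OC)c1 | intermediate
8 | dibutylboron (Z)-enolate of 7 | CCCCB(CCCC)O/C(=C\Oc1c(Br)cc(C(=O)OC)cc1OC)N1C(=O)OC[C@@H]1Cc1ccccc1 | intermediate
9 | dibutylboron aldolate of 10 | COc1cc([C@@H](OB(CCCC)CCCC)[C@@H](C(=O)N2C(=O)OC[C@@H]2Cc2ccccc2)Oc2c(Br)cc(C(=O)OC)cc2OC)cc(OC)c1OCc1ccccc1 | intermediate
10 | methyl 4-{[(1R,2S)-1-[4-(benzyloxy)-3,5-dimethoxyphenyl]-3-[(4S)-4-benzyl-2-oxo-1,3-oxazolidin-3-yl]-1-hydroxy-3-oxopropan-2-yl]oxy}-3-bromo-5-methoxybenzoate | COc1cc([C@@H](O)[C@@H](C(=O)N2C(=O)OC[C@@H]2Cc2ccccc2)Oc2c(Br)cc(C(=O)OC)cc2OC)cc(OC)c1OCc1ccccc1 | intermediate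
11 | methyl 4-{[(1R,2R)-1-[4-(benzyloxy)-3,5-dimethoxyphenyl]-1,3-dihydroxypropan-2-yl]oxy}-3-bromo-5-methoxybenzoate | COc1cc([C@@H](O)[C@@H](CO)Oc2c(Br)cc(C(=O)OC)cc2OC)cc(OC)c1OCc1ccccc1 | intermediate
12 | methyl 4-{[(4R,5R)-4-[4-(benzyloxy)-3,5-dimethoxyphenyl]-2,2-dibutyl-1,3,2-dioxastanninan-5-yl]oxy}-3-bromo-5-methoxybenzoate | COc1cc([C@H]2O[Sn](CCCC)(CCCC)OC[C@H]2Oc2c(Br)cc(C(=O)OC)cc2OC)cc(OC)c1OCc1ccccc1 | intermediate
13 | methyl 4-{[(1R,2R)-3-(benzyloxy)-1-[4-(benzyloxy)-3,5-dimethoxyphenyl]-1-hydroxypropan-2-yl]oxy}-3-bromo-5-methoxybenzoate | COc1cc([C@@H](O)[C@@H](COCc2ccccc2)Oc2c(Br)cc(C(=O)OC)cc2OC)cc(OC)c1OCc1ccccc1 | intermediate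
14 | methyl (2R,3R)-2-[(benzyloxy)methyl]-3-[4-(benzyloxy)-3,5-dimethoxyphenyl]-8-methoxy-2,3-dihydro-1,4-benzodioxine-6-carboxylate | COc1cc([C@H]2Oc3cc(C(=O)OC)cc(OC)c3O[C@@H]2COCc2ccccc2)cc(OC)c1OCc1ccccc1 | intermediate
15 | 2',4',6'-trifluoroacetophenone | CC(=O)c1c(F)cc(F)cc1F | starting material
16 | lithium 1-(2,4,6-trifluorophenyl)ethen-1-olate | [Li+].[O-]C(=C)c1c(F)cc(F)cc1F | intermediate
17 | 1-{(2R,3R)-2-[(benzyloxy)methyl]-3-[4-(benzyloxy)-3,5-dimethoxyphenyl]-8-methoxy-2,3-dihydro-1,4-benzodioxin-6-yl}-3-(2,4,6-trifluorophenyl)propane-1,3-dione | COc1cc([C@H]2Oc3cc(C(=O)CC(=O)c4c(F)cc(F)cc4F)cc(OC)c3O[C@@H]2COCc5ccccc5)cc(OC)c1OCc6ccccc6 | intermediate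
18 | 2-{(2R,3R)-2-[(benzyloxy)methyl]-3-[4-(benzyloxy)-3,5-dimethoxyphenyl]-8-methoxy-2,3-dihydro-1,4-benzodioxin-6-yl}-5,7-difluoro-4H-chromen-4-one | COc1cc([C@H]2Oc3cc(-c4cc(=O)c5c(F)cc(F)cc5o4)cc(OC)c3O[C@@H]2COCc6ccccc6)cc(OC)c1OCc7ccccc7 | intermediate
19 | 7-(benzyloxy)-2-{(2R,3R)-2-[(benzyloxy)methyl]-3-[4-(benzyloxy)-3,5-dimethoxyphenyl]-8-methoxy-2,3-dihydro-1,4-benzodioxin-6-yl}-5-fluoro-4H-chromen-4-one | COc1cc([C@H]2Oc3cc(-c4cc(=O)c5c(F)cc(OCc6ccccc6)cc5o4)cc(OC)c3O[C@@H]2COCc7ccccc7)cc(OC)c1OCc8ccccc8 | intermediate
20 | 5,7-bis(benzyloxy)-2-{(2R,3R)-2-[(benzyloxy)methyl]-3-[4-(benzyloxy)-3,5-dimethoxyphenyl]-8-methoxy-2,3-dihydro-1,4-benzodioxin-6-yl}-4H-chromen-4-one | COc1cc([C@H]2Oc3cc(-c4cc(=O)c5c(OCc6ccccc6)cc(OCc7ccccc7)cc5o4)cc(OC)c3O[C@@H]2COCc8ccccc8)cc(OC)c1OCc9ccccc9 | intermediate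
21 | palstatin, 5,7-dihydroxy-2-[(2R,3R)-3-(4-hydroxy-3,5-dimethoxyphenyl)-2-(hydroxymethyl)-8-methoxy-2,3-dihydro-1,4-benzodioxin-6-yl]-4H-chromen-4-one | COc1cc([C@H]2Oc3cc(-c4cc(=O)c5c(O)cc(O)cc5o4)cc(OC)c3O[C@@H]2CO)cc(OC)c1O | target

## Step count and least certain steps

Total step count: 11. Longest linear sequence: 10 steps (steps 2 to 11, from 3 and 4).

Step 9 (key step). The most likely failures are cleavage of the diketonate by adventitious hydroxide (retro-Claisen), or substitution of the activated fluorides of the product by amine formed from the solvent on prolonged heating. Fallback, from 14 back to 18: the ring oxygen is bought in place and ring C is closed by carbonyl condensation, not at the arene. 1-(2,4-Difluoro-6-hydroxyphenyl)ethanone (CC(=O)c1c(O)cc(F)cc1F) is converted with excess LiN(SiMe3)2 in THF at −78 °C into its dianion and condensed with ester 14 to give the ortho-hydroxyaryl diketone, 1-{(2R,3R)-2-[(benzyloxy)methyl]-3-[4-(benzyloxy)-3,5-dimethoxyphenyl]-8-methoxy-2,3-dihydro-1,4-benzodioxin-6-yl}-3-(2,4-difluoro-6-hydroxyphenyl)propane-1,3-dione F1. Acid-catalysed cyclodehydration (catalytic TsOH, toluene, 80 °C) then forms the O1–C2 bond and gives 18.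

Step 10. The second exchange may stall after the first fluoride is replaced, or the alkoxide may add at C2 and open the pyranone, followed by cleavage. Fallback, from 14 back to 20: the fluorine strategy is dropped for ring A. The dianion of 1-[2,4-bis(benzyloxy)-6-hydroxyphenyl]ethanone (CC(=O)c1c(O)cc(OCc2ccccc2)cc1OCc1ccccc1), made with LiN(SiMe3)2 in THF, is condensed with ester 14 to give 1-[2,4-bis(benzyloxy)-6-hydroxyphenyl]-3-{(2R,3R)-2-[(benzyloxy)methyl]-3-[4-(benzyloxy)-3,5-dimethoxyphenyl]-8-methoxy-2,3-dihydro-1,4-benzodioxin-6-yl}propane-1,3-dione F2. Cyclodehydration with catalytic TsOH in toluene gives 20.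

Step 8. Acyl substitution at the electron-rich methyl ester may be slow, leaving the enolate time to attack a C–F bond of unenolised ketone or to condense with itself. Fallback, from 14 back to 17: the ester is replaced by a stronger acyl donor. Saponification (LiOH, THF/MeOH/H2O) gives (2R,3R)-2-[(benzyloxy)methyl]-3-[4-(benzyloxy)-3,5-dimethoxyphenyl]-8-methoxy-2,3-dihydro-1,4-benzodioxine-6-carboxylic acid F3. Oxalyl chloride with catalytic DMF in CH2Cl2 gives the corresponding 6-carbonyl chloride F4, which is added at −78 °C to two equivalents of enolate 16 to give 17 by C-acylation.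

Step 7. The beta-aryloxy alkoxide may undergo a Smiles-type aryl migration at the ring carbon para to the ester, which would transpose the two dioxane oxygens; reductive loss of bromide and slow coupling of the hindered secondary alkoxide are further risks. Fallback, from 13 back to 14: the bond formed is changed from aryl–O to C7''–O. Miyaura borylation (B2pin2, Pd(dppf)Cl2, KOAc, dioxane, 90 °C) gives methyl 4-{[(1R,2R)-3-(benzyloxy)-1-[4-(benzyloxy)-3,5-dimethoxyphenyl]-1-hydroxypropan-2-yl]oxy}-3-methoxy-5-(4,4,5,5-tetramethyl-1,3,2-dioxaborolan-2-yl)benzoate F5. Oxidation (NaBO3·4H2O, THF/H2O, rt) gives the phenol, methyl 4-{[(1R,2R)-3-(benzyloxy)-1-[4-(benzyloxy)-3,5-dimethoxyphenyl]-1-hydroxypropan-2-yl]oxy}-3-hydroxy-5-methoxybenzoate F6. Catalytic TsOH in CH2Cl2 ionises the electron-rich benzylic alcohol and the phenol closes the ring reversibly; the untouched C8'' centre should direct the closure to the more stable trans dioxane 14.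

Step 11. Over-reduction is the concern: hydrogenolysis of the cyclic benzylic C7''–O bond or saturation of the C2=C3 bond before the last benzyl ether is gone. Fallback, from 20 directly to 21: non-reductive debenzylation with BCl3 and pentamethylbenzene as cation scavenger in CH2Cl2 at −78 °C, which makes no new compound (F0). Ionisation at C7'' by the Lewis acid would have to be watched.

## Further compounds

F1 | step 9 | 1-{(2R,3R)-2-[(benzyloxy)methyl]-3-[4-(benzyloxy)-3,5-dimethoxyphenyl]-8-methoxy-2,3-dihydro-1,4-benzodioxin-6-yl}-3-(2,4-difluoro-6-hydroxyphenyl)propane-1,3-dione | COc1cc([C@H]2Oc3cc(C(=O)CC(=O)c4c(O)cc(F)cc4F)cc(OC)c3O[C@@H]2COCc5ccccc5)cc(OC)c1OCc6ccccc6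
F2 | step 10 | 1-[2,4-bis(benzyloxy)-6-hydroxyphenyl]-3-{(2R,3R)-2-[(benzyloxy)methyl]-3-[4-(benzyloxy)-3,5-dimethoxyphenyl]-8-methoxy-2,3-dihydro-1,4-benzodioxin-6-yl}propane-1,3-dione | COc1cc([C@H]2Oc3cc(C(=O)CC(=O)c4c(O)cc(OCc5ccccc5)cc4OCc6ccccc6)cc(OC)c3O[C@@H]2COCc7ccccc7)cc(OC)c1OCc8ccccc8
F3 | step 8 | (2R,3R)-2-[(benzyloxy)methyl]-3-[4-(benzyloxy)-3,5-dimethoxyphenyl]-8-methoxy-2,3-dihydro-1,4-benzodioxine-6-carboxylic acid | COc1cc([C@H]2Oc3cc(C(=O)O)cc(OC)c3O[C@@H]2COCc4ccccc4)cc(OC)c1OCc5ccccc5
F4 | step 8 | (2R,3R)-2-[(benzyloxy)methyl]-3-[4-(benzyloxy)-3,5-dimethoxyphenyl]-8-methoxy-2,3-dihydro-1,4-benzodioxine-6-carbonyl chloride | COc1cc([C@H]2Oc3cc(C(=O)Cl)cc(OC)c3O[C@@H]2COCc4ccccc4)cc(OC)c1OCc5ccccc5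
F5 | step 7 | methyl 4-{[(1R,2R)-3-(benzyloxy)-1-[4-(benzyloxy)-3,5-dimethoxyphenyl]-1-hydroxypropan-2-yl]oxy}-3-methoxy-5-(4,4,5,5-tetramethyl-1,3,2-dioxaborolan-2-yl)benzoate | COc1cc([C@@H](O)[C@@H](COCc2ccccc2)Oc2c(B3OC(C)(C)C(C)(C)O3)cc(C(=O)OC)cc2OC)cc(OC)c1OCc1ccccc1
F6 | step 7 | methyl 4-{[(1R,2R)-3-(benzyloxy)-1-[4-(benzyloxy)-3,5-dimethoxyphenyl]-1-hydroxypropan-2-yl]oxy}-3-hydroxy-5-methoxybenzoate | COc1cc([C@@H](O)[C@@H](COCc2ccccc2)Oc2c(O)cc(C(=O)OC)cc2OC)cc(OC)c1OCc1ccccc1
F0 | step 11 | none | none
A1 | alternative 1 | methyl (2R,3R)-3-(4-hydroxy-3,5-dimethoxyphenyl)-2-(hydroxymethyl)-8-methoxy-2,3-dihydro-1,4-benzodioxine-6-carboxylate | COc1cc([C@H]2Oc3cc(C(=O)OC)cc(OC)c3O[C@@H]2CO)cc(OC)c1O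
A2 | alternative 1 | methyl 3-hydroxy-4-{[(2S)-1-hydroxy-3-(4-hydroxy-3,5-dimethoxyphenyl)propan-2-yl]oxy}-5-methoxybenzoate | COc1cc(C[C@@H](CO)Oc2c(O)cc(C(=O)OC)cc2OC)cc(OC)c1O
A3 | alternative 2 | (2R,3R)-3-[4-(benzyloxy)-3,5-dimethoxyphenyl]-2-(hydroxymethyl)-8-methoxy-2,3-dihydro-1,4-benzodioxine-6-carbaldehyde | COc1cc([C@H]2Oc3cc(C=O)cc(OC)c3O[C@@H]2CO)cc(OC)c1OCc4ccccc4
A4 | alternative 2 | 3-{(R)-[4-(benzyloxy)-3,5-dimethoxyphenyl][(2S)-oxiran-2-yl]methoxy}-4-hydroxy-5-methoxybenzaldehyde | COc1cc([C@@H](Oc2cc(C=O)cc(OC)c2O)[C@@H]2CO2)cc(OC)c1OCc1ccccc1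
A5 | alternative 3 | (2R,3R)-2-[(benzyloxy)methyl]-3-[4-(benzyloxy)-3,5-dimethoxyphenyl]-6-(1,3-dioxolan-2-yl)-8-methoxy-2,3-dihydro-1,4-benzodioxine | COc1cc([C@H]2Oc3cc(C4OCCO4)cc(OC)c3O[C@@H]2COCc5ccccc5)cc(OC)c1OCc6ccccc6
A6 | alternative 3 | (1R,2R)-3-(benzyloxy)-1-[4-(benzyloxy)-3,5-dimethoxyphenyl]-2-[2-bromo-4-(1,3-dioxolan-2-yl)-6-methoxyphenoxy]propan-1-ol | COc1cc([C@@H](O)[C@@H](COCc2ccccc2)Oc2c(Br)cc(C3OCCO3)cc2OC)cc(OC)c1OCc1ccccc1
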